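The target is disconnected at both C6–O ester bonds into the centrosymmetric α‑truxillic diacid (cyclobutane from head‑to‑tail [2+2] photodimerisation of p‑coumaric acid) and two molecules of one bicyclic amino alcohol, joined by a double Mitsunobu reaction with inversion at C6.
The amino alcohol comes from a cis‑fused N‑methoxycarbonyl ketone (LiAlH4 gives N–CH3 and the C6 alcohol), and this from a β‑keto ester on an N‑acyl‑1,4‑dihydropyridine (hydrogenation sets C4 and C7a, then decarboxylation and C7 equilibration).
Feature used: C4a, the ring‑fusion carbon, is the γ (para) carbon of the pyridine latent in the piperidine ring N2–C1–C7a–C4a–C4–C3, and it lies β to the C6 carbonyl through C5. The enol carbon C5 of a chain C7–C6–C5 anchored at C7a can therefore add to C4a once the nitrogen is acylated, forming C4a–C5 and the cyclopentanone ring C4a–C5–C6–C7–C7a.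
Ring order: pyridine (bought) → cyclopentanone (step 4) → piperidine by hydrogenation (step 5); cyclobutane made separately (step 9); union in step 12.

Key step: step 4

Remark (assumption): the enantiomer of the thiourea catalyst that delivers the 4aS product cannot be predicted and is fixed in a screen (both catalyst enantiomers are accessible). C7 is left racemic on purpose up to step 7, where it is set by equilibration.

Step 1
Reactants: 1 3-bromo-5-methylpyridine; 2 tert-butyl propanoate
Product: 3 tert-butyl 2-(5-methylpyridin-3-yl)propanoate (racemic)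
Conditions: LiHMDS, Pd2(dba)3 (1 mol%), P(t-Bu)3 (2 mol%), toluene, rt
Reagents that add atoms: none
Why: Palladium-catalysed α-arylation of the ester lithium enolate (oxidative addition of 1, transmetallation, C–C reductive elimination) is reliable for 3-bromopyridines and tert-butyl esters; the new α-centre is formed racemic on purpose because it becomes the labile C7.

Step 2
Reactants: 3 tert-butyl 2-(5-methylpyridin-3-yl)propanoate
Product: 4 2-(5-methylpyridin-3-yl)propanoic acid (racemic)
Conditions: TFA, CH2Cl2, rt; then neutralisation to the isoelectric point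
Reagents that add atoms: none
Why: Acidolysis of the tert-butyl ester by the AAL1 path (loss of 2-methylpropene) leaves the pyridine and the acid untouched.

Step 3
Reactants: 4 2-(5-methylpyridin-3-yl)propanoic acid; 5 potassium methyl malonate
Product: 7 methyl 4-(5-methylpyridin-3-yl)-3-oxopentanoate (racemic), via acyl imidazolide 6 (not isolated)
Conditions: CDI, THF, rt; then 5, MgCl2, Et3N, THF, rt → 50 °C; pH 6 work-up
Reagents that add atoms: none
Why: Masamune–Brooks chain extension, in which the acyl imidazolide C-acylates the magnesium chelate of the malonate half-ester and the adduct loses CO2, gives the β-keto ester under nearly neutral conditions that the pyridine tolerates.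

Step 4
Reactants: 7 methyl 4-(5-methylpyridin-3-yl)-3-oxopentanoate; 8 methyl chloroformate
Product: 10 dimethyl (4aS)-4,7-dimethyl-6-oxo-4a,5,6,7-tetrahydro-2H-cyclopenta[c]pyridine-2,5-dicarboxylate (C5/C7 epimers), via N-methoxycarbonylpyridinium chloride 9 (not isolated)
Conditions: 8 (1.1 equiv), chiral tert-leucine amido-thiourea (2-arylpyrrolidine amide, 3,5-bis(trifluoromethyl)phenyl thiourea; 10 mol%), MTBE, −60 °C; then i-Pr2NEt (1.2 equiv, syringe pump), −60 °C
Reagents that add atoms: none
Why: Proposed new method: 8 acylates the pyridine nitrogen of 7 to give the N-methoxycarbonylpyridinium chloride 9, whose chloride is held by the two thiourea N–H bonds so that the chiral catalyst·chloride complex stays ion-paired over one face of the cation; as the amine takes the C5 proton, the β-keto ester carbon C5 adds to the γ-carbon (pyridine C4, future C4a) and the product is an N-acyl-1,4-dihydropyridine. The closest known reaction types are the intramolecular addition of tethered β-dicarbonyl carbons to N-alkoxycarbonylpyridinium ions under achiral mediation and the thiourea anion-binding-catalysed enantioselective addition of enol-type nucleophiles to N-acyl pyridinium, quinolinium and isoquinolinium chlorides; their union, an intramolecular enantioselective γ-closure with a free β-keto ester, has not been shown. The cyclopentanone (C4a–C5–C6–C7–C7a) closes in a 5-(enolexo)-exo-trig mode, because C5 reacts through the ester enol(ate) C5=C(OMe)O with the C6 carbonyl twisted out of conjugation, which is why no chelating metal is used (a planar chelated keto-enolate would force the disfavoured 5-enolendo geometry). C4a, the only stereocentre that matters here, is set by the catalyst (4aS), whereas C5 and C7 stay enolisable under the amine and are not controlled. The step needs γ- over α-selectivity (C4a against C1, both five-ring closures) and C- over O-attack: the soft, doubly stabilised carbon prefers the γ-carbon with the largest LUMO coefficient, the carbamate screens C1, and α- or O-adducts re-ionise at −60 °C much faster than the γ-adduct and so drain into 10. Product 10 is kept cold, is present partly as its ammonium enolate (which cannot re-open) and is hydrogenated at once, so that the γ-closure does not reverse and erode the enantiomeric purity.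

Step 5
Reactants: 10 dimethyl (4aS)-4,7-dimethyl-6-oxo-4a,5,6,7-tetrahydro-2H-cyclopenta[c]pyridine-2,5-dicarboxylate (crude)
Product: 11 dimethyl (4R,4aS,7aR)-4,7-dimethyl-6-oxooctahydro-2H-cyclopenta[c]pyridine-2,5-dicarboxylate (C5/C7 epimers)
Conditions: H2 (5 atm), 5% Rh/Al2O3, EtOAc, rt
Reagents that add atoms: none
Why: Heterogeneous syn-hydrogenation of both enecarbamate C=C bonds (a known reduction of N-acyl-1,4-dihydropyridines to N-acylpiperidines) should occur from the convex face of the folded bicycle, the face of H4a, which sets C7a (R, cis ring fusion) and C4 (R, H4 cis to H4a); C5 epimerises through its enol and can turn its ester away from the catalyst, and rhodium does not reduce the ketone under these conditions.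

Step 6
Reactants: 11 dimethyl (4R,4aS,7aR)-4,7-dimethyl-6-oxooctahydro-2H-cyclopenta[c]pyridine-2,5-dicarboxylate
Product: 12 methyl (4R,4aS,7aR)-4,7-dimethyl-6-oxooctahydro-2H-cyclopenta[c]pyridine-2-carboxylate (C7 epimers)
Conditions: LiCl, H2O, DMSO, 130 °C
Reagents that add atoms: none
Why: Krapcho dealkoxycarbonylation, in which chloride demethylates the β-keto ester by SN2 at the O-methyl group and the β-keto carboxylate loses CO2, leaves the unactivated methyl carbamate and the non-enolisable centres C4, C4a and C7a unaffected.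

Step 7
Reactants: 12 methyl (4R,4aS,7aR)-4,7-dimethyl-6-oxooctahydro-2H-cyclopenta[c]pyridine-2-carboxylate (C7 epimers)
Product: 13 methyl (4R,4aS,7S,7aR)-4,7-dimethyl-6-oxooctahydro-2H-cyclopenta[c]pyridine-2-carboxylate
Conditions: NaOMe (0.2 equiv), MeOH, rt
Reagents that add atoms: none
Why: Epimerisation through the C6 enolate under thermodynamic control should place the C7 methyl group on the convex face, trans to the C7a–C1 bond (7S), and methoxide exchange at the methyl carbamate is degenerate.

Step 8
Reactants: 13 methyl (4R,4aS,7S,7aR)-4,7-dimethyl-6-oxooctahydro-2H-cyclopenta[c]pyridine-2-carboxylate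
Product: 14 (4R,4aS,6S,7S,7aR)-2,4,7-trimethyloctahydro-1H-cyclopenta[c]pyridin-6-ol (6-endo alcohol; OH trans to the C7 methyl and cis to the piperidine ring)
Conditions: LiAlH4, THF, −78 °C → reflux
Reagents that add atoms: none
Why: Hydride reduction with LiAlH4 should add hydride to C6 from the convex face at low temperature, because the piperidine ring screens the concave face at both β-carbons, giving the endo (6S) alcohol, and at reflux the methyl carbamate is reduced to the N-methyl amine.

Step 9
Reactants: 15 p-coumaric acid (two molecules)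
Product: 16 (1α,2α,3β,4β)-2,4-bis(4-hydroxyphenyl)cyclobutane-1,3-dicarboxylic acid (4,4′-dihydroxy-α-truxillic acid; achiral)
Conditions: hν (Pyrex-filtered Hg lamp), ground crystals suspended in hexane, rt
Reagents that add atoms: none
Why: Topochemical [2+2] photocycloaddition, in which the crystal stacks the molecules head-to-tail across an inversion centre with parallel C=C bonds about 4 Å apart, dictates the centrosymmetric α-truxillic dimer with all four cyclobutane centres fixed by the lattice.

Step 10
Reactants: 16 4,4′-dihydroxy-α-truxillic acid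
Product: 17 dibenzyl (1α,2α,3β,4β)-2,4-bis[4-(benzyloxy)phenyl]cyclobutane-1,3-dicarboxylate
Conditions: BnBr (4.4 equiv), K2CO3, DMF, 60 °C
Reagents that add atoms: benzyl bromide, BrCc1ccccc1
Why: Fourfold SN2 alkylation (Williamson ether synthesis at the phenols, carboxylate alkylation at the acids) uses carbonate, a base too weak to epimerise the cyclobutane C–H bonds.

Step 11
Reactants: 17 dibenzyl (1α,2α,3β,4β)-2,4-bis[4-(benzyloxy)phenyl]cyclobutane-1,3-dicarboxylate
Product: 18 (1α,2α,3β,4β)-2,4-bis[4-(benzyloxy)phenyl]cyclobutane-1,3-dicarboxylic acid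
Conditions: LiOH, THF/H2O, 50 °C; then 1 M HCl
Reagents that add atoms: lithium hydroxide, [Li+].[OH-]
Why: Saponification (BAc2) cleaves only the two benzyl esters, the benzyl aryl ethers being inert to hydroxide, and the α-truxillate configuration is not epimerised by alkali at this temperature.

Step 12
Reactants: 14 (4R,4aS,6S,7S,7aR)-2,4,7-trimethyloctahydro-1H-cyclopenta[c]pyridin-6-ol (2.2 equiv); 18 (1α,2α,3β,4β)-2,4-bis[4-(benzyloxy)phenyl]cyclobutane-1,3-dicarboxylic acid
Product: 19 bis[(4R,4aS,6R,7S,7aR)-2,4,7-trimethyloctahydro-1H-cyclopenta[c]pyridin-6-yl] (1α,2α,3β,4β)-2,4-bis[4-(benzyloxy)phenyl]cyclobutane-1,3-dicarboxylate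
Conditions: PPh3, DIAD, THF, 0 °C → rt
Reagents that add atoms: none
Why: Double Mitsunobu esterification activates each C6 hydroxyl group as its alkoxyphosphonium ion, which a carboxylate of 18 displaces by SN2 with inversion (6S to 6R) from the open convex face, and the tertiary amine does not interfere.

Step 13
Reactants: 19 bis-benzyl ether of the target
Product: 20 bis[(4R,4aS,6R,7S,7aR)-2,4,7-trimethyloctahydro-1H-cyclopenta[c]pyridin-6-yl] (1α,2α,3β,4β)-2,4-bis(4-hydroxyphenyl)cyclobutane-1,3-dicarboxylate (CNP0180864.2)
Conditions: H2 (1 atm), 10% Pd/C, EtOAc/MeOH, rt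
Reagents that add atoms: none
Why: Hydrogenolysis of the two benzyl aryl ethers on palladium leaves the alkyl esters, the tertiary amines and the cyclobutane untouched and sets no stereocentre.

Compound list
1 | 3-bromo-5-methylpyridine | Cc1cncc(Br)c1 | starting material
2 | tert-butyl propanoate | CCC(=O)OC(C)(C)C | starting material
3 | tert-butyl 2-(5-methylpyridin-3-yl)propanoate (racemic) | Cc1cncc(C(C)C(=O)OC(C)(C)C)c1 | intermediate
4 | 2-(5-methylpyridin-3-yl)propanoic acid (racemic) | Cc1cncc(C(C)C(=O)O)c1 | intermediate
5 | potassium methyl malonate | COC(=O)CC(=O)[O-].[K+] | starting material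
6 | 1-(1H-imidazol-1-yl)-2-(5-methylpyridin-3-yl)propan-1-one (acyl imidazolide, not isolated) | Cc1cncc(C(C)C(=O)n2ccnc2)c1 | intermediate
7 | methyl 4-(5-methylpyridin-3-yl)-3-oxopentanoate (racemic) | Cc1cncc(C(C)C(=O)CC(=O)OC)c1 | intermediate
8 | methyl chloroformate | COC(=O)Cl | starting material
9 | 1-(methoxycarbonyl)-3-(5-methoxy-3,5-dioxopentan-2-yl)-5-methylpyridin-1-ium chloride (not isolated) | Cc1c[n+](C(=O)OC)cc(C(C)C(=O)CC(=O)OC)c1.[Cl-] | intermediate
10 | dimethyl (4aS)-4,7-dimethyl-6-oxo-4a,5,6,7-tetrahydro-2H-cyclopenta[c]pyridine-2,5-dicarboxylate (C5/C7 epimers) | CC1C2=CN(C(=O)OC)C=C(C)[C@@H]2C(C(=O)OC)C1=O | intermediate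
11 | dimethyl (4R,4aS,7aR)-4,7-dimethyl-6-oxooctahydro-2H-cyclopenta[c]pyridine-2,5-dicarboxylate (C5/C7 epimers) | CC1[C@@H]2CN(C(=O)OC)C[C@H](C)[C@@H]2C(C(=O)OC)C1=O | intermediate
12 | methyl (4R,4aS,7aR)-4,7-dimethyl-6-oxooctahydro-2H-cyclopenta[c]pyridine-2-carboxylate (C7 epimers) | CC1[C@@H]2CN(C(=O)OC)C[C@H](C)[C@@H]2CC1=O | intermediate
13 | methyl (4R,4aS,7S,7aR)-4,7-dimethyl-6-oxooctahydro-2H-cyclopenta[c]pyridine-2-carboxylate | C[C@H]1[C@@H]2CN(C(=O)OC)C[C@H](C)[C@@H]2CC1=O | intermediate
14 | (4R,4aS,6S,7S,7aR)-2,4,7-trimethyloctahydro-1H-cyclopenta[c]pyridin-6-ol | C[C@H]1[C@@H]2CN(C)C[C@H](C)[C@@H]2C[C@@H]1O | intermediate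
15 | p-coumaric acid, (E)-3-(4-hydroxyphenyl)prop-2-enoic acid | O=C(O)/C=C/c1ccc(O)cc1 | starting material
16 | (1α,2α,3β,4β)-2,4-bis(4-hydroxyphenyl)cyclobutane-1,3-dicarboxylic acid | OC(=O)[C@H]1[C@H](c2ccc(O)cc2)[C@H](C(=O)O)[C@H]1c1ccc(O)cc1 | intermediate
17 | dibenzyl (1α,2α,3β,4β)-2,4-bis[4-(benzyloxy)phenyl]cyclobutane-1,3-dicarboxylate | O=C(OCc1ccccc1)[C@H]1[C@H](c2ccc(OCc3ccccc3)cc2)[C@H](C(=O)OCc2ccccc2)[C@H]1c1ccc(OCc2ccccc2)cc1 | intermediate
18 | (1α,2α,3β,4β)-2,4-bis[4-(benzyloxy)phenyl]cyclobutane-1,3-dicarboxylic acid | OC(=O)[C@H]1[C@H](c2ccc(OCc3ccccc3)cc2)[C@H](C(=O)O)[C@H]1c1ccc(OCc2ccccc2)cc1 | intermediate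
19 | bis[(4R,4aS,6R,7S,7aR)-2,4,7-trimethyloctahydro-1H-cyclopenta[c]pyridin-6-yl] (1α,2α,3β,4β)-2,4-bis[4-(benzyloxy)phenyl]cyclobutane-1,3-dicarboxylate | C[C@H]1[C@@H]2CN(C)C[C@H](C)[C@@H]2C[C@H]1OC(=O)[C@H]1[C@H](c2ccc(OCc3ccccc3)cc2)[C@H](C(=O)O[C@@H]2C[C@@H]3[C@@H](CN(C)C[C@@H]3C)[C@@H]2C)[C@H]1c1ccc(OCc2ccccc2)cc1 | intermediate
20 | bis[(4R,4aS,6R,7S,7aR)-2,4,7-trimethyloctahydro-1H-cyclopenta[c]pyridin-6-yl] (1α,2α,3β,4β)-2,4-bis(4-hydroxyphenyl)cyclobutane-1,3-dicarboxylate | C[C@H]1[C@@H]2CN(C)C[C@H](C)[C@@H]2C[C@H]1OC(=O)[C@H]1[C@H](c2ccc(O)cc2)[C@H](C(=O)O[C@@H]2C[C@@H]3[C@@H](CN(C)C[C@@H]3C)[C@@H]2C)[C@H]1c1ccc(O)cc1 | target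

Total step count: 13. Longest linear sequence: 10 steps (steps 1–8, 12, 13); steps 9–11 form the convergent branch.

Steps most likely to fail

1. Step 4 (proposed new method). What may go wrong: insufficient enantiofacial discrimination at C4a; closure at the α-carbon C1 or at the enol oxygen; O-acylation of the enol by the chloroformate; re-opening of the γ-adduct with loss of enantiomeric purity. The fallback uses known chemistry only: C4a–C5 is made intermolecularly, the ring is closed by a Dieckmann condensation and the enantiomers are separated. It sets out from acid 4 and comes back at ketone 13.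
   - Fischer esterification of 4 (MeOH, H2SO4, reflux) gives methyl 2-(5-methylpyridin-3-yl)propanoate F1.
   - Acylation of F1 with methyl chloroformate 8 in the presence of 1-(tert-butyldimethylsilyloxy)-1-methoxyethene (CH2Cl2, −78 → 0 °C) should give methyl 4-(2-methoxy-2-oxoethyl)-3-(1-methoxy-1-oxopropan-2-yl)-5-methyl-4H-pyridine-1-carboxylate F2, by the known γ-addition of ketene silyl acetals to N-alkoxycarbonylpyridinium ions.
   - Dieckmann condensation (KOt-Bu, THF, 0 °C) forms C5–C6 and is driven by the enolate of the product that keeps a C5–H between two carbonyl groups; it gives racemic 10 F3.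
   - Steps 5, 6 and 7, run on racemic material, give racemic 11 F4, racemic 12 F5 and racemic 13 F6.
   - Preparative chromatography of F6 on a chiral stationary phase (SFC, amylose carbamate phase) returns the (4R,4aS,7S,7aR) enantiomer 13.

2. Step 5. What may go wrong: poor facial selectivity at C7a or C4 (a C7 methyl group on the convex face hinders approach to C7a), scrambling of the doubly allylic C4a–H on the metal surface, or incomplete reduction of the second enecarbamate. The fallback replaces steric approach control on a surface by coordination-directed delivery in solution; it sets out from 10 and comes back at 11. Homogeneous hydrogenation with the cationic iridium complex [Ir(cod)(PCy3)(py)]PF6 in CH2Cl2 under H2 is used. The C5 ester carbonyl lies on the convex face in the favoured C5 epimer (trans to C4); it should bind iridium and guide both hydrogen additions to the face of H4a. No new compound is made (F0).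

3. Step 12. What may go wrong: elimination of the activated cyclopentanol instead of substitution, stalling at the mono-ester, or slow SN2 because the bulky truxillate has to enter next to the C7 methyl group. The fallback separates the inversion from the coupling; it sets out from 14 and comes back at 19.
   - Mitsunobu inversion of 14 with the small, more acidic 4-nitrobenzoic acid (PPh3, DIAD, toluene) gives (4R,4aS,6R,7S,7aR)-2,4,7-trimethyloctahydro-1H-cyclopenta[c]pyridin-6-yl 4-nitrobenzoate F7.
   - Methanolysis (K2CO3, MeOH, rt) gives the 6-exo alcohol (4R,4aS,6R,7S,7aR)-2,4,7-trimethyloctahydro-1H-cyclopenta[c]pyridin-6-ol F8.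
   - Steglich esterification of F8 (2.2 equiv) with diacid 18 (EDC·HCl, DMAP, CH2Cl2) proceeds with retention at C6 and gives 19.

Further compounds
F1 | step 4 | methyl 2-(5-methylpyridin-3-yl)propanoate (racemic) | Cc1cncc(C(C)C(=O)OC)c1
F2 | step 4 | methyl 4-(2-methoxy-2-oxoethyl)-3-(1-methoxy-1-oxopropan-2-yl)-5-methyl-4H-pyridine-1-carboxylate (racemic, both diastereomers) | COC(=O)N1C=C(C)C(CC(=O)OC)C(C(C)C(=O)OC)=C1
F3 | step 4 | racemic 10, dimethyl 4,7-dimethyl-6-oxo-4a,5,6,7-tetrahydro-2H-cyclopenta[c]pyridine-2,5-dicarboxylate | CC1C2=CN(C(=O)OC)C=C(C)C2C(C(=O)OC)C1=O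
F4 | step 4 | racemic 11 (1:1 mixture of both enantiomers) | CC1[C@@H]2CN(C(=O)OC)C[C@H](C)[C@@H]2C(C(=O)OC)C1=O.CC1[C@H]2CN(C(=O)OC)C[C@@H](C)[C@H]2C(C(=O)OC)C1=O
F5 | step 4 | racemic 12 (1:1 mixture of both enantiomers) | CC1[C@@H]2CN(C(=O)OC)C[C@H](C)[C@@H]2CC1=O.CC1[C@H]2CN(C(=O)OC)C[C@@H](C)[C@H]2CC1=O
F6 | step 4 | racemic 13 (1:1 mixture of both enantiomers) | C[C@H]1[C@@H]2CN(C(=O)OC)C[C@H](C)[C@@H]2CC1=O.C[C@@H]1[C@H]2CN(C(=O)OC)C[C@@H](C)[C@H]2CC1=O
F0 | step 5 | none | none
F7 | step 12 | (4R,4aS,6R,7S,7aR)-2,4,7-trimethyloctahydro-1H-cyclopenta[c]pyridin-6-yl 4-nitrobenzoate | C[C@H]1[C@@H]2CN(C)C[C@H](C)[C@@H]2C[C@H]1OC(=O)c1ccc(cc1)[N+](=O)[O-]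
F8 | step 12 | (4R,4aS,6R,7S,7aR)-2,4,7-trimethyloctahydro-1H-cyclopenta[c]pyridin-6-ol | C[C@H]1[C@@H]2CN(C)C[C@H](C)[C@@H]2C[C@H]1O
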